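The dusk flask cannot have stopped for want of partner, and yet it stopped.

in all of them: substrate 0.20 M; catalyst 40 mM
- midnight: partner 0.18 M; protic impurity 0.040 M; run made earlier
- autumn: partner 0.35 M; protic impurity 0.040 M; run made earlier
- dusk: partner 0.57 M; protic impurity 0.040 M; run made earlier
- Tuesday's: partner 0.760 M; protic impurity 0.0400 M; time 6.0 d
- Saturday's: partner 0.190 M; protic impurity 0.0400 M; time 6.0 d
- Monday's: partner 0.380 M; protic impurity 0.0400 M; time 6.0 d

| run | time / d | target / % | substrate / % |
|---|---|---|---|
| midnight | 0.833 | 22 | 0 |
| midnight | 1.67 | 26 | 0 |
| midnight | 2.50 | 26 | 0 |
| midnight | 3.00 | 27 | 0 |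
| midnight | 4.00 | 25 | 1 |
| autumn | 0.417 | 40 | 4 |
| autumn | 1.04 | 39 | 0 |
| autumn | 2.08 | 37 | 0 |
| autumn | 3.00 | 41 | 2 |
| autumn | 4.00 | 42 | 0 |
| dusk | 0.333 | 50 | 4 |
| dusk | 0.625 | 56 | 4 |
| dusk | 1.25 | 53 | 3 |
| dusk | 2.00 | 55 | 1 |
| dusk | 4.00 | 55 | 2 |

(readings scatter by 2 percentage points)



- which of the two there is more of at the end, Tuesday's (side product / target)
- which of the two there is more of at the end, Saturday's (side product / target)
- which of the two there is more of at the end, Monday's (side product / target)
- target at the end, in percent of the substrate charged, Tuesday's
- target at the end, in percent of the substrate charged, Saturday's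
- target at the end, in percent of the substrate charged, Monday's

In the dusk run the substrate reads 2% at 4.00 d while the target holds near 54.8%. At one partner per substrate, that target has used 0.110 M of partner, less than the 0.57 M charged. So the plateau is a division of the substrate, not a shortage. I take the remainder to be side product, and the plateau rises with the partner charge.

Let x be the share of substrate ending as target, s the share ending as side product, a the substrate charge and p the partner charge. Suppose target forms against side product in the ratio of free partner to a constant K. Replace the falling partner curve by its mean, b:

x/s = b/K, with b = p − a·x/2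

Plateau means give my values of K = b·s/x:

midnight: 26.0% target, K = 0.438 M
autumn: 39.7% target, K = 0.470 M
dusk: 54.8% target, K = 0.426 M

Their mean, 0.445 M, is my crossover partner concentration: the value of b at which target and side product form equally, a selectivity factor with units. It is an effective value, since b takes no account of partner lost to the protic impurity. Following the whole curve in the midnight run gives 0.434 M instead of 0.438 M, so the mean costs 0.957%.

My reckoning then gives:

Tuesday's: 61.1%
Saturday's: 26.8%
Monday's: 43.1%

Target leads where b exceeds K. Tuesday's b is 0.699 M, while Monday's is 0.337 M.

For Tuesday's the forecast gives 61% target, with target the larger. For Saturday's it gives 27% target, with side product the larger. For Monday's it gives 43% target, with side product the larger. It adds: “Tuesday's value is an extrapolation, so it is less certain”.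

Tuesday's flask ends at 62.4% target, with target the larger. Saturday's flask ends at 25.2% target, with side product the larger. Monday's flask ends at 43.0% target, with side product the larger. Tuesday's flask repeats the dusk puzzle: it ends with 78.3% of its partner free and 37.6% side product. Read from that end state, K is 0.421 M, beside your 0.445 M.

    substrate + catalyst → catalyst + intermediate (k = 0.00230 /M/s)
    partner + catalyst + intermediate → catalyst + target (k = 0.0390 /M²/s)
    intermediate → side product (k = 6.20 × 10⁻⁴ /s)
    partner + protic impurity → quenched reagent (k = 0.00100 /M/s)

Catalyst enters the target step and not the side step, so scale K by the catalyst charges. For a neighbour of Monday's with 0.10 M catalyst, K becomes 0.178 M, and the same reckoning gives 64.0% target. The computed flask gives 64.0%, with target holding most of the substrate.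

Readings and results were computed on assumed constants; the scatter is artificial.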